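Locants used: C1 (quaternary, geranyl), C2H2–C3H=C4(Me)–C5H (ring B, closed by C14), C6H2, C7H, C8Me2, O9, C10=C11(prenyl)–C12=O, carbinol carbons C13 and C14; ring A = C1,C12,C11,C10,C13,C14; ring C = C5,C6,C7,C13,C14; ring D = C7,C8,O9,C10,C13.
Retrosynthesis: C6–C7 and C5–C14 are cut together, which opens rings B and C to a (2Z)-3-methylpenta-2,4-dienyl chain on C1, a C14 ketone and a radical site at C7. C1–C2, C1–geranyl, C11–prenyl, O9–C10 and C7–C13 are cut next, which leaves 2,6-dimethoxy-1,4-benzoquinone.
Enabling feature: C7 and C14 are 1,3 across the quaternary carbinol C13 and not conjugated, so one can be a radical and the other a ketone. C5=C6 is a diene terminus, so a C7 radical adds at C6 and the allyl unit, reduced to allylchromium, adds through C5 to C14. Ring A has a hidden mirror plane through C12 and C13.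
Forward order: ring A (quinone) → C7/C8/O9 unit by one dianion addition → ring D by desymmetrising oxa-Michael closure → C11 prenyl (bromination, Stille) → C1 geranyl, then C1 dienyl → rings B and C together in the last step.
Stereochemistry: C13 from the chiral phosphoric acid step; C1 by alkylation anti to the pseudo-axial C13–OH; C7, C5 and C14 arise in the last step and are fixed by the three cis ring fusions.

Key step: step 13

Remark: the ester-bearing carbon C7 is carried as a mixture of epimers from 6 to 21; it becomes a planar radical in step 13, so only C13 and C1 decide the outcome.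

Step 1
Reactants: 1 tert-butyl acetate; 2 acetone
Product: 3 tert-butyl 3-hydroxy-3-methylbutanoate
Conditions: LiN(iPr)2, THF, −78 °C; then 2; AcOH
Reagents that add atoms: none
Why: Aldol addition of the lithium ester enolate to acetone gives the β-hydroxy ester, and no stereocentre is formed.

Step 2
Reactants: 3 tert-butyl 3-hydroxy-3-methylbutanoate; 4 2,6-dimethoxy-1,4-benzoquinone
Product: 6 quinol diol tert-butyl ester, via dilithium dianion 5 (not isolated)
Conditions: LiN(iPr)2 (2.1 equiv), THF, −78 to −30 °C; then addition to 4, THF, −78 °C; AcOH, −78 °C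
Reagents that add atoms: none
Why: The alkoxide/enolate dianion of the β-hydroxy ester (the species of the Fráter–Seebach alkylation, which does not β-eliminate) should add 1,2 to the quinone carbonyl flanked by the two methoxy-bearing carbons (the other carbonyl is a doubly vinylogous ester), as in quinol syntheses from ester enolates and quinones; C7 is formed without control, C13 stays prochiral, and the cold acidic quench prevents alkoxide-driven ring closure.

Step 3
Reactants: 6 quinol diol tert-butyl ester
Product: 7 bicyclic dienone of rings A and D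
Conditions: (R)-3,3′-bis(2,4,6-triisopropylphenyl)-1,1′-binaphthyl-2,2′-diyl hydrogen phosphate (10 mol %), 5 Å molecular sieves, toluene, 25 °C
Reagents that add atoms: none
Why: Chiral Brønsted acid-catalysed desymmetrising intramolecular oxa-Michael addition of the tertiary alcohol to one of the two diastereotopic β-methoxy enone arms (5-exo), followed by loss of methanol, is the cyclohexadienone desymmetrisation known for tethered alcohols; the catalyst (or its enantiomer, according to the sense of induction) selects the arm and so sets C13, and the sieves take up methanol so that the closure is not reversed.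

Step 4
Reactants: 7 bicyclic dienone of rings A and D
Product: 8 C1,C11-dibromide
Conditions: NBS (2.1 equiv), MeCN, 0 °C
Reagents that add atoms: N-bromosuccinimide, O=C1CCC(=O)N1Br
Why: Electrophilic α-bromination of both vinylogous ester α-carbons (addition to the enol ether, loss of a proton) is done while the molecule holds no isolated olefin, and no stereocentre is touched.

Step 5
Reactants: 8 C1,C11-dibromide
Product: 10 C11-bromo vinylogous acid, via lithium bromoenolate 9 (not isolated)
Conditions: LiI, EtOAc, 60 °C; then aq. NaHSO3, 0 °C
Reagents that add atoms: none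
Why: Iodide cleaves only the O–methyl bond (SN2 dealkylation of a vinylogous methyl ester), so ring D cannot move to the other arm and C13 keeps its configuration; bisulfite then removes the electrophilic bromine of the 2-bromo-1,3-dione, while the vinyl bromide at C11 stays.

Step 6
Reactants: 10 C11-bromo vinylogous acid; 11 tributyl(3-methylbut-2-en-1-yl)stannane
Product: 12 C11-prenyl vinylogous acid
Conditions: Pd(PPh3)4 (5 mol %), CuI (10 mol %), iPr2NEt, DMF, 60 °C
Reagents that add atoms: none
Why: Stille coupling of the α-bromo vinylogous ester with the prenylstannane should give the linear prenyl group by reductive elimination at the less hindered allyl terminus; the amine holds the acidic enol as its salt so that the allylstannane is not protonated.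

Step 7
Reactants: 12 C11-prenyl vinylogous acid; 13 geranyl acetate
Product: 14 C1-geranyl vinylogous acid
Conditions: Pd(PPh3)4 (5 mol %), Et3N, THF, 25 °C
Reagents that add atoms: none
Why: Tsuji–Trost C-allylation of the cyclic 1,3-dione carbon C1 by the π-allylpalladium complex of geranyl acetate, with attack at the unsubstituted terminus, keeps the E-olefin; C1 stays enolised, so no stereocentre forms.

Step 8
Reactants: 15 (2Z)-3-methylpent-2-en-4-yn-1-ol
Product: 16 (2Z)-3-methylpenta-2,4-dien-1-ol
Conditions: H2 (1 atm), Pd/CaCO3 poisoned with Pb(OAc)2, quinoline, EtOAc, 0 °C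
Reagents that add atoms: none
Why: Lindlar semihydrogenation reduces the terminal alkyne to the vinyl group and leaves the Z-trisubstituted olefin untouched.

Step 9
Reactants: 16 (2Z)-3-methylpenta-2,4-dien-1-ol
Product: 17 (2Z)-1-bromo-3-methylpenta-2,4-diene
Conditions: PBr3 (0.4 equiv), Et2O, −20 °C
Reagents that add atoms: phosphorus tribromide, BrP(Br)Br
Why: Bromination of the primary allylic alcohol through its phosphite ester (SN2) at low temperature should keep the Z geometry; the bromide is used at once.

Step 10
Reactants: 14 C1-geranyl vinylogous acid; 17 (2Z)-1-bromo-3-methylpenta-2,4-diene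
Product: 18 C1-quaternary tert-butyl ester
Conditions: Cs2CO3, MeCN, 0 °C
Reagents that add atoms: none
Why: C-alkylation of the 2-geranyl-1,3-dione enolate with the allylic bromide creates the quaternary centre C1; ring D holds C7 pseudo-equatorial and the C13 hydroxyl pseudo-axial, so the dienyl group should enter anti to that hydroxyl, that is cis to C7, which is the arrangement step 13 needs.

Step 11
Reactants: 18 C1-quaternary tert-butyl ester
Product: 20 carboxylic acid silylated at the C13 oxygen, via bis-silylated ester 19 (not isolated)
Conditions: Me3SiOTf, 2,6-lutidine, CH2Cl2, −78 to 0 °C; then MeOH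
Reagents that add atoms: trimethylsilyl trifluoromethanesulfonate, C[Si](C)(C)OS(=O)(=O)C(F)(F)F
Why: Buffered silyl triflate cleaves the tert-butyl ester by silyl transfer and loss of isobutene without acid that would harm the diene; it also silylates the C13 hydroxyl (which blocks β-lactone formation in step 12), and methanol frees only the silyl ester.

Step 12
Reactants: 20 carboxylic acid silylated at the C13 oxygen
Product: 21 N-(acyloxy)phthalimide
Conditions: N-hydroxyphthalimide, DIC, DMAP (cat.), CH2Cl2, 25 °C
Reagents that add atoms: N-hydroxyphthalimide, O=C1N(O)C(=O)c2ccccc12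
Why: Carbodiimide (Steglich-type) esterification turns the hindered acid into the redox-active ester that serves as the radical precursor.

Step 13
Reactants: 21 N-(acyloxy)phthalimide
Product: 26 CNP0323114.1, via C7 radical 22 (not isolated), via nine-membered allyl radical 23 (not isolated), via allylchromium dichloride 24 (not isolated), via bis-silyl ether 25 (not isolated)
Conditions: CrCl2 (20 mol %), Mn powder, Me3SiCl, DMF–THF, 25 °C, slow addition of 21 (final 0.002 M); then 1 M HCl, THF, 0 °C
Reagents that add atoms: none
Why: Proposed new method: CrCl2 (kept at a low stationary concentration by Mn and Me3SiCl) transfers one electron to the N-(acyloxy)phthalimide, which loses CO2 and phthalimide anion to give the secondary radical 22 at C7; 22 adds to the diene terminus C6, the allyl radical 23 is reduced by a second CrCl2 to allylchromium 24, and 24 adds through its γ-carbon C5 to the C14 ketone, the chromium alkoxide being silylated to 25 and unmasked to 26 by the acidic work-up. The closest known reaction types are the chromium-mediated three-component coupling of alkyl halides with 1,3-dienes and carbonyl compounds (radical–polar crossover with Nozaki–Hiyama–Kishi-type allylation) and the chromium-mediated decarboxylative addition of redox-active esters to carbonyl groups; what is new is that radical source, diene and ketone sit on one ring, so that the coupling becomes a (3+2) annulation. Ring closure: the nine-membered ring forms first by 9-endo-trig radical addition (only the bonds C1–C2, C2–C3 and C4–C5 rotate, because of the Z-olefin), then ring B (six-membered) and ring C (five-membered) form together by transannular allylation, attack through C3 being excluded because it would give a four-membered ring. Stereocentres: at C7 the chain can reach only the face of ring D that carries C14 (cis C/D fusion), at C14 the allyl carbon arrives on the face that carries the chain so that the new hydroxyl is cis to the C13 oxygen, and at C5 the hydrogen stays on the outside of the nine-membered ring (cis B/C fusion), so all three are relayed from C13 and C1. The step needs the 9-endo addition to outrun capture of 22 by CrCl2 (an alkylchromium at C7 would expel the ring D oxygen), the 1,2-acyl shift of this β-keto radical and 6-exo additions to C3 or to the geranyl olefin: ring D holds C7 pseudo-equatorial, which puts those nearer carbons and the allylic hydrogens out of reach and forbids a vinyl shift, and slow addition with catalytic CrCl2 limits capture. The regiochemistry at the diene (bond to C6, then bond at C5) is the innate one for radical addition to a 1,3-diene followed by γ-attack of an allylmetal.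

Compound list
1 | tert-butyl acetate | CC(=O)OC(C)(C)C | starting material
2 | acetone | CC(C)=O | starting material
3 | tert-butyl 3-hydroxy-3-methylbutanoate | CC(C)(O)CC(=O)OC(C)(C)C | intermediate
4 | 2,6-dimethoxy-1,4-benzoquinone | COC1=CC(=O)C=C(OC)C1=O | starting material
5 | dilithium dianion of 3 (lithium alkoxide, lithium ester enolate; not isolated) | [Li+].[Li+].CC(C)([O-])C=C([O-])OC(C)(C)C | intermediate
6 | tert-butyl 3-hydroxy-2-(1-hydroxy-2,6-dimethoxy-4-oxocyclohexa-2,5-dien-1-yl)-3-methylbutanoate (racemic at C7; C13 prochiral) | COC1=CC(=O)C=C(OC)C1(O)C(C(=O)OC(C)(C)C)C(C)(C)O | intermediate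
7 | tert-butyl 3a-hydroxy-4-methoxy-2,2-dimethyl-6-oxo-2,3,3a,6-tetrahydro-1-benzofuran-3-carboxylate (C13 = C3a as in the target; both epimers at C7 = C3) | COC1=CC(=O)C=C2OC(C)(C)C(C(=O)OC(C)(C)C)[C@@]12O | intermediate
8 | 5,7-dibromo derivative of 7 (bromine on C1 and C11) | COC1=C(Br)C(=O)C(Br)=C2OC(C)(C)C(C(=O)OC(C)(C)C)[C@@]12O | intermediate
9 | lithium enolate of the 2-bromo-1,3-dione from O-demethylation of 8 (not isolated) | [Li+].[O-]C1=C(Br)C(=O)C(Br)=C2OC(C)(C)C(C(=O)OC(C)(C)C)[C@@]12O | intermediate
10 | tert-butyl 7-bromo-3a,4-dihydroxy-2,2-dimethyl-6-oxo-2,3,3a,6-tetrahydro-1-benzofuran-3-carboxylate (vinylogous acid, bromine on C11) | OC1=CC(=O)C(Br)=C2OC(C)(C)C(C(=O)OC(C)(C)C)[C@@]12O | intermediate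
11 | tributyl(3-methylbut-2-en-1-yl)stannane | CCCC[Sn](CCCC)(CCCC)CC=C(C)C | starting material
12 | 7-(3-methylbut-2-en-1-yl) analogue of 10 (prenyl on C11) | OC1=CC(=O)C(CC=C(C)C)=C2OC(C)(C)C(C(=O)OC(C)(C)C)[C@@]12O | intermediate
13 | geranyl acetate, (2E)-3,7-dimethylocta-2,6-dien-1-yl acetate | CC(=O)OC/C=C(\C)CCC=C(C)C | starting material
14 | 5-[(2E)-3,7-dimethylocta-2,6-dien-1-yl] derivative of 12 (geranyl on enolised C1) | CC(C)=CCC/C(C)=C/CC1=C(O)[C@]2(O)C(C(=O)OC(C)(C)C)C(C)(C)OC2=C(CC=C(C)C)C1=O | intermediate
15 | (2Z)-3-methylpent-2-en-4-yn-1-ol | C#C/C(C)=C\CO | starting material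
16 | (2Z)-3-methylpenta-2,4-dien-1-ol | C=C/C(C)=C\CO | intermediate
17 | (2Z)-1-bromo-3-methylpenta-2,4-diene | C=C/C(C)=C\CBr | intermediate
18 | tert-butyl ester with quaternary C1 carrying geranyl (cis to C13–OH) and (2Z)-3-methylpenta-2,4-dienyl (cis to C7), ketones at C12 and C14, rings A and D | CC(C)=CCC/C(C)=C/C[C@]1(C/C=C(C)\C=C)C(=O)C(CC=C(C)C)=C2OC(C)(C)C(C(=O)OC(C)(C)C)[C@@]2(O)C1=O | intermediate
19 | trimethylsilyl ester and C13 trimethylsilyl ether from 18 (not isolated) | CC(C)=CCC/C(C)=C/C[C@]1(C/C=C(C)\C=C)C(=O)C(CC=C(C)C)=C2OC(C)(C)C(C(=O)O[Si](C)(C)C)[C@@]2(O[Si](C)(C)C)C1=O | intermediate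
20 | carboxylic acid at C7 with C13–OSiMe3 | CC(C)=CCC/C(C)=C/C[C@]1(C/C=C(C)\C=C)C(=O)C(CC=C(C)C)=C2OC(C)(C)C(C(=O)O)[C@@]2(O[Si](C)(C)C)C1=O | intermediate
21 | N-(acyloxy)phthalimide of 20 | CC(C)=CCC/C(C)=C/C[C@]1(C/C=C(C)\C=C)C(=O)C(CC=C(C)C)=C2OC(C)(C)C(C(=O)ON3C(=O)c4ccccc4C3=O)[C@@]2(O[Si](C)(C)C)C1=O | intermediate
22 | secondary radical at C7 (not isolated) | CC(C)=CCC/C(C)=C/C[C@]1(C/C=C(C)\C=C)C(=O)C(CC=C(C)C)=C2OC(C)(C)[CH][C@@]2(O[Si](C)(C)C)C1=O | intermediate
23 | nine-membered-ring allyl radical, C6–C7 formed (not isolated) | CC(C)=CCC/C(C)=C/C[C@]12C/C=C(C)\[CH]C[C@@H]3C(C)(C)OC(=C(CC=C(C)C)C1=O)[C@]3(O[Si](C)(C)C)C2=O | intermediate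
24 | allylchromium dichloride, chromium on C3, olefin C4=C5 (not isolated) | CC(C)=CCC/C(C)=C/C[C@]12CC([Cr](Cl)Cl)C(C)=CC[C@@H]3C(C)(C)OC(=C(CC=C(C)C)C1=O)[C@]3(O[Si](C)(C)C)C2=O | intermediate
25 | bis(trimethylsilyl) ether of 26 at the C13 and C14 oxygens (not isolated) | CC(C)=CCC/C(C)=C/C[C@]12CC=C(C)[C@@H]3C[C@@H]4C(C)(C)OC(=C(CC=C(C)C)C1=O)[C@]4(O[Si](C)(C)C)[C@@]32O[Si](C)(C)C | intermediate
26 | CNP0323114.1, tetracycle of rings A to D with cis-diol at C13/C14 | CC(C)=CCC/C(C)=C/C[C@]12CC=C(C)[C@@H]3C[C@@H]4C(C)(C)OC(=C(CC=C(C)C)C1=O)[C@]4(O)[C@@]32O | target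

Total step count: 13. Longest linear sequence: 11 steps (steps 1 to 7 and 10 to 13); steps 8 and 9 make the side-chain bromide.

Steps most likely to fail

1. Step 13 (proposed new method). The C7 radical may be captured by divalent chromium before the nine-membered closure and then lose the ring D oxygen by β-elimination, or the β-keto radical may undergo acyl migration. Fallback with known reactions, in which the ring closure is split into a polarity-matched radical step and an ionic step; it sets out from 14. Michael addition of 14 to penta-1,4-dien-3-one (Et3N, MeCN, 0 °C) should give the C1-quaternary vinyl ketone F1. Me3SiOTf/2,6-lutidine, then methanol, gives the silylated acid F2, and N-hydroxyphthalimide/DIC gives the redox-active ester F3. A reductive decarboxylative Giese cyclisation (Zn, NiCl2·6H2O cat., LiCl, DMF, high dilution) adds the nucleophilic C7 radical to the enone terminus and gives the nine-membered diketone F4. KN(SiMe3)2, then Me3SiCl, effects the transannular aldol addition of C5 to the C14 ketone and gives the bis-silylated ketol F5. KN(SiMe3)2/PhNTf2 gives the C3=C4 enol triflate F6, and Me2CuLi replaces the triflate by methyl. This returns to the route at 25, which the acidic work-up of step 13 converts into 26.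

2. Step 3. The tether already carries the C7 stereocentre, so catalyst control over the choice of arm may be incomplete for one of the two substrate enantiomers, and reversible transetherification may erode the selectivity. Fallback by resolution instead of asymmetric catalysis; it sets out from 6. Diphenyl hydrogen phosphate (5 mol %, toluene, 5 Å sieves) closes ring D without enantiocontrol to the racemic bicyclic dienone F7. Preparative chromatography on a chiral stationary phase separates the C13 antipodes and returns to the route at 7.

3. Step 10. O-alkylation may compete with C-alkylation, the dienyl group may enter on the wrong face of C1, and the allylic bromide may undergo transposition. Only the isomer with the dienyl chain cis to C7 can cyclise in step 13. Fallback by inverting the order of the two C1 alkylations; it sets out from 12. Alkylation of 12 with 17 (Cs2CO3, MeCN) gives the C1-dienyl vinylogous acid F8. The Tsuji–Trost reaction with 13 (Pd(PPh3)4, Et3N) then creates the quaternary centre with the geranyl group entering last, which inverts the facial outcome and returns to the route at 18. In this order the palladium catalyst also converts O-allylated material into the C-allylated product through the π-allyl complex.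

Further compounds
F1 | step 13 | C1-quaternary vinyl ketone: 18 with a 3-oxopent-4-enyl chain in place of the dienyl chain | CC(C)=CCC/C(C)=C/C[C@]1(CCC(=O)C=C)C(=O)C(CC=C(C)C)=C2OC(C)(C)C(C(=O)OC(C)(C)C)[C@@]2(O)C1=O
F2 | step 13 | carboxylic acid of F1 with C13–OSiMe3 | CC(C)=CCC/C(C)=C/C[C@]1(CCC(=O)C=C)C(=O)C(CC=C(C)C)=C2OC(C)(C)C(C(=O)O)[C@@]2(O[Si](C)(C)C)C1=O
F3 | step 13 | N-(acyloxy)phthalimide of F2 | CC(C)=CCC/C(C)=C/C[C@]1(CCC(=O)C=C)C(=O)C(CC=C(C)C)=C2OC(C)(C)C(C(=O)ON3C(=O)c4ccccc4C3=O)[C@@]2(O[Si](C)(C)C)C1=O
F4 | step 13 | nine-membered diketone (C6–C7 formed, ketones at C4 and C14) | CC(C)=CCC/C(C)=C/C[C@]12CCC(=O)CC[C@@H]3C(C)(C)OC(=C(CC=C(C)C)C1=O)[C@]3(O[Si](C)(C)C)C2=O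
F5 | step 13 | tetracyclic C4 ketone, bis(trimethylsilyl) ether at the C13 and C14 oxygens | CC(C)=CCC/C(C)=C/C[C@]12CCC(=O)[C@@H]3C[C@@H]4C(C)(C)OC(=C(CC=C(C)C)C1=O)[C@]4(O[Si](C)(C)C)[C@@]32O[Si](C)(C)C
F6 | step 13 | C3=C4 enol triflate of F5 | CC(C)=CCC/C(C)=C/C[C@]12CC=C(OS(=O)(=O)C(F)(F)F)[C@@H]3C[C@@H]4C(C)(C)OC(=C(CC=C(C)C)C1=O)[C@]4(O[Si](C)(C)C)[C@@]32O[Si](C)(C)C
F7 | step 3 | racemic 7 (both configurations at C13) | COC1=CC(=O)C=C2OC(C)(C)C(C(=O)OC(C)(C)C)C12O
F8 | step 10 | C1-[(2Z)-3-methylpenta-2,4-dienyl] vinylogous acid (12 alkylated at enolised C1) | C=C/C(C)=C\CC1=C(O)[C@]2(O)C(C(=O)OC(C)(C)C)C(C)(C)OC2=C(CC=C(C)C)C1=O
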